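Aspidin AB is cut at the C3–CH2 bridge into acetylfilicinic acid (ring B) and a fully substituted ring A. Ring A (C1 butyryl, C2 OH, C3 CH2, C4 OH, C5 CH3, C6 OCH3) is built by a Danheiser benzannulation. The adjacent C5–CH3/C6–OCH3 pair is the triple bond of 1-methoxypropyne, and C1–C4, with their H/O/H/O pattern, are a 3-alkoxycyclobutenone. One thermal operation forms C4–C5 and C6–C1, closes ring A and delivers three differentiated oxygens (C4 OH, C2 O-i-Pr, C6 OCH3). The precursor is 3-isopropoxycyclobut-2-enone. C1 is then butyrylated by directed lithiation, C3 is formylated, and the rings are joined by reductive alkylation.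

Key step: step 3

Remark on the chemistry: the target has no stereocentre, and ring B is drawn in the enol tautomer of the target SMILES. Electrophilic acylation of the benzannulation product would favour C3 (ortho to the free OH), so C1 is addressed by lithiation. The C2 oxygen therefore carries isopropyl, which is inert to n-BuLi and is cleaved before methyl, and not a benzylic group.

Step 1
Reactants: 1 2-chloro-1,1-dimethoxyethane
Product: 3 1-methoxyprop-1-yne, via lithium methoxyacetylide 2 (not isolated)
Conditions: LiNH2 (3.0 equiv), liq. NH3, −33 °C; then MeI (1.0 equiv), −33 °C; H2O work-up, distillation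
Reagents that add atoms: iodomethane, CI
Why: Three equivalents of LiNH2 remove CH3OH, then HCl, then the acetylenic proton (double β-elimination and deprotonation), and SN2 C-methylation of acetylide 2 completes the standard one-pot alkoxyalkyne synthesis from a chloroacetaldehyde acetal.

Step 2
Reactants: 4 3-ethoxycyclobut-2-en-1-one
Product: 5 3-(propan-2-yloxy)cyclobut-2-en-1-one
Conditions: i-PrOH (solvent, dry), camphorsulfonic acid (5 mol %), 50 °C, EtOH stripped by repeated concentration and refilling
Reagents that add atoms: propan-2-ol, CC(C)O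
Why: Acid-catalysed addition–elimination at C3 of the vinylogous ester (transetherification), driven by excess i-PrOH and removal of EtOH, installs an O-substituent that tolerates heat and n-BuLi and can later be cleaved in preference to an aryl methyl ether.

Step 3
Reactants: 5 3-(propan-2-yloxy)cyclobut-2-en-1-one; 3 1-methoxyprop-1-yne
Product: 10 3-methoxy-2-methyl-5-(propan-2-yloxy)phenol, via vinylketene 6 (not isolated), via alkenylcyclobutenone 7 (not isolated), via dienylketene 8 (not isolated), via cyclohexadienone 9 (not isolated)
Conditions: 5 (1 equiv), 3 (2.5 equiv), toluene (0.5 M), sealed tube, 120 °C then 150 °C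
Reagents that add atoms: none
Why: Danheiser benzannulation: thermal 4π-electrocyclic opening of 5 (cleaving the C(=O)–CH2 bond) gives vinylketene 6, which adds ynol ether 3 in a regioselective (2+2) cycloaddition to give 7 and so forms C4–C5 and C6–C1. A second 4π opening gives dienylketene 8, whose disrotatory 6π-electrocyclisation re-forms the C3–C4 bond and closes ring A as dienone 9, and tautomerisation gives phenol 10. The closest known reaction type is the benzannulation of cyclobutenones with alkoxyalkynes to resorcinol monoethers; the 3-alkoxy donor should only raise the temperature needed for the first opening. No stereocentre remains, since the one in 7 is lost on ring opening. The selectivity needed is the orientation of the (2+2) step, and it is secured by the polarisation of 3: its methyl-bearing carbon is the nucleophilic terminus and attacks the ketene carbonyl carbon, so CH3 ends ortho and OCH3 meta to the new OH. A methoxyalkyne cannot lose an alkene by retro-ene fragmentation at these temperatures, and the three oxygens emerge as OH (C4), O-i-Pr (C2) and OCH3 (C6).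

Step 4
Reactants: 10 3-methoxy-2-methyl-5-(propan-2-yloxy)phenol
Product: 11 [3-methoxy-2-methyl-5-(propan-2-yloxy)phenoxy]tri(propan-2-yl)silane
Conditions: TIPSCl, imidazole, DMF, rt
Reagents that add atoms: chlorotri(propan-2-yl)silane, CC(C)[Si](Cl)(C(C)C)C(C)C
Why: Standard phenol silylation masks the acidic OH, and the bulky, poorly coordinating OTIPS group, pushed toward C3 by the C5 methyl, shields C3–H for the next step.

Step 5
Reactants: 11 [3-methoxy-2-methyl-5-(propan-2-yloxy)phenoxy]tri(propan-2-yl)silane; 12 N-methoxy-N-methylbutanamide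
Product: 15 1-{2-methoxy-3-methyl-6-(propan-2-yloxy)-4-[tri(propan-2-yl)silyloxy]phenyl}butan-1-one, via aryllithium 13 (not isolated), via lithium hemiaminal adduct 14 (not isolated)
Conditions: n-BuLi, TMEDA, THF, 0 °C; then 12, −78 → 0 °C; AcOH quench
Reagents that add atoms: none
Why: Directed ortho-metalation followed by Weinreb ketone synthesis: C1–H lies between two coordinating alkyl ether oxygens (C6 OCH3, C2 O-i-Pr) and should be removed in preference to C3–H beside the OTIPS group, and chelated adduct 14 releases the ketone only on quench, so over-addition is excluded.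

Step 6
Reactants: 15 1-{2-methoxy-3-methyl-6-(propan-2-yloxy)-4-[tri(propan-2-yl)silyloxy]phenyl}butan-1-one
Product: 18 1-(4,6-dihydroxy-2-methoxy-3-methylphenyl)butan-1-one (pseudo-aspidinol), via dichloroboron chelate 16 (not isolated), via silyl-protected hydroxyketone 17 (not isolated)
Conditions: BCl3 (1.5 equiv), CH2Cl2, −78 → −10 °C; MeOH quench, concentrate; then TBAF, AcOH, THF, 0 °C
Reagents that add atoms: none
Why: Chelation-assisted Lewis-acid ether cleavage followed by fluoride desilylation: ketone-bound BCl3 ionises the secondary O–i-Pr bond far faster than it attacks a methyl ether, the six-membered chelate 16 then occupies the carbonyl and protects the C6 OCH3, and buffered TBAF removes the aryl TIPS ether without touching ketone or methyl ether.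

Step 7
Reactants: 18 1-(4,6-dihydroxy-2-methoxy-3-methylphenyl)butan-1-one
Product: 20 3-butanoyl-2,6-dihydroxy-4-methoxy-5-methylbenzaldehyde, via chloro(methoxy)methyl arene 19 (not isolated)
Conditions: Cl2CHOMe, TiCl4, CH2Cl2, −20 → 0 °C; then aq. HCl
Reagents that add atoms: dichloromethyl methyl ether, COC(Cl)Cl; water, O
Why: Rieche formylation: C3, between the two free hydroxyls, is the only unsubstituted carbon of the still strongly activated acylphloroglucinol ring, hydrolysis of 19 gives the doubly hydrogen-bonded aldehyde, and the reagent spares the α-carbon of the o-hydroxyaryl ketone, which chloroiminium reagents can attack.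

Step 8
Reactants: 21 2,4,6-trihydroxyacetophenone
Product: 23 2-acetyl-3,5-dihydroxy-6,6-dimethylcyclohexa-2,4-dien-1-one (acetylfilicinic acid), via C-methylphloracetophenone 22 (not isolated)
Conditions: NaOMe (3 equiv), MeI (2.2 equiv), MeOH, 0 °C → rt; aq. HCl
Reagents that add atoms: iodomethane, CI
Why: Base-mediated dearomative C-alkylation of an acylphloroglucinol: the phenoxide is C-methylated to 22, whose methyl-bearing carbon is the most nucleophilic site and takes the second methyl, and limiting MeI restrains methylation of the remaining ring CH.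

Step 9
Reactants: 20 3-butanoyl-2,6-dihydroxy-4-methoxy-5-methylbenzaldehyde; 23 2-acetyl-3,5-dihydroxy-6,6-dimethylcyclohexa-2,4-dien-1-one
Product: 25 aspidin AB, via Knoevenagel alkylidene 24 (not isolated)
Conditions: L-proline (20 mol %), Hantzsch ester (diethyl 2,6-dimethyl-1,4-dihydropyridine-3,5-dicarboxylate, 1.1 equiv), EtOH, 25–40 °C
Reagents that add atoms: none
Why: Organocatalytic three-component reductive alkylation (proline-catalysed Knoevenagel condensation, then Hantzsch ester transfer hydrogenation): the only C–H acidic ring carbon of 23 condenses with 20 to the electron-poor alkylidene 24, which should accept hydride at the benzylic carbon faster than a second dione, so the unsymmetrical CH2 bridge forms without the scrambling of formaldehyde couplings.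

Compound list
1 | 2-chloro-1,1-dimethoxyethane | COC(CCl)OC | starting material
2 | lithium methoxyacetylide | [Li]C#COC | intermediate
3 | 1-methoxyprop-1-yne | CC#COC | intermediate
4 | 3-ethoxycyclobut-2-en-1-one | CCOC1=CC(=O)C1 | starting material
5 | 3-(propan-2-yloxy)cyclobut-2-en-1-one | CC(C)OC1=CC(=O)C1 | intermediate
6 | 3-(propan-2-yloxy)buta-1,3-dien-1-one (vinylketene) | C=C(OC(C)C)C=C=O | intermediate
7 | 3-methoxy-2-methyl-4-[1-(propan-2-yloxy)ethenyl]cyclobut-2-en-1-one (racemic) | O=C1C(C)=C(OC)C1C(=C)OC(C)C | intermediate
8 | (3E)-3-methoxy-2-methyl-5-(propan-2-yloxy)hexa-1,3,5-trien-1-one (dienylketene) | O=C=C(C)/C(OC)=C\C(=C)OC(C)C | intermediate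
9 | 3-methoxy-2-methyl-5-(propan-2-yloxy)cyclohexa-2,4-dien-1-one | O=C1CC(OC(C)C)=CC(OC)=C1C | intermediate
10 | 3-methoxy-2-methyl-5-(propan-2-yloxy)phenol | Cc1c(O)cc(OC(C)C)cc1OC | intermediate
11 | [3-methoxy-2-methyl-5-(propan-2-yloxy)phenoxy]tri(propan-2-yl)silane | Cc1c(O[Si](C(C)C)(C(C)C)C(C)C)cc(OC(C)C)cc1OC | intermediate
12 | N-methoxy-N-methylbutanamide | CCCC(=O)N(C)OC | starting material
13 | {2-methoxy-3-methyl-6-(propan-2-yloxy)-4-[tri(propan-2-yl)silyloxy]phenyl}lithium | [Li]c1c(OC(C)C)cc(O[Si](C(C)C)(C(C)C)C(C)C)c(C)c1OC | intermediate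
14 | lithium 1-[methoxy(methyl)amino]-1-{2-methoxy-3-methyl-6-(propan-2-yloxy)-4-[tri(propan-2-yl)silyloxy]phenyl}butan-1-olate (racemic) | CCCC(O[Li])(N(C)OC)c1c(OC(C)C)cc(O[Si](C(C)C)(C(C)C)C(C)C)c(C)c1OC | intermediate
15 | 1-{2-methoxy-3-methyl-6-(propan-2-yloxy)-4-[tri(propan-2-yl)silyloxy]phenyl}butan-1-one | CCCC(=O)c1c(OC(C)C)cc(O[Si](C(C)C)(C(C)C)C(C)C)c(C)c1OC | intermediate
16 | {2-butanoyl-3-methoxy-4-methyl-5-[tri(propan-2-yl)silyloxy]phenoxy}dichloroborane | CCCC(=O)c1c(OB(Cl)Cl)cc(O[Si](C(C)C)(C(C)C)C(C)C)c(C)c1OC | intermediate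
17 | 1-{6-hydroxy-2-methoxy-3-methyl-4-[tri(propan-2-yl)silyloxy]phenyl}butan-1-one | CCCC(=O)c1c(O)cc(O[Si](C(C)C)(C(C)C)C(C)C)c(C)c1OC | intermediate
18 | 1-(4,6-dihydroxy-2-methoxy-3-methylphenyl)butan-1-one (pseudo-aspidinol) | CCCC(=O)c1c(O)cc(O)c(C)c1OC | intermediate
19 | 1-{3-[chloro(methoxy)methyl]-2,4-dihydroxy-6-methoxy-5-methylphenyl}butan-1-one (racemic) | CCCC(=O)c1c(O)c(C(Cl)OC)c(O)c(C)c1OC | intermediate
20 | 3-butanoyl-2,6-dihydroxy-4-methoxy-5-methylbenzaldehyde | CCCC(=O)c1c(O)c(C=O)c(O)c(C)c1OC | intermediate
21 | 2,4,6-trihydroxyacetophenone | CC(=O)c1c(O)cc(O)cc1O | starting material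
22 | 1-(2,4,6-trihydroxy-3-methylphenyl)ethan-1-one | CC(=O)c1c(O)cc(O)c(C)c1O | intermediate
23 | 2-acetyl-3,5-dihydroxy-6,6-dimethylcyclohexa-2,4-dien-1-one (acetylfilicinic acid) | CC(=O)C1=C(O)C=C(O)C(C)(C)C1=O | intermediate
24 | 2-acetyl-6-[(3-butanoyl-2,6-dihydroxy-4-methoxy-5-methylphenyl)methylidene]-3-hydroxy-4,4-dimethylcyclohex-2-ene-1,5-dione | CCCC(=O)c1c(O)c(C=C2C(=O)C(C)(C)C(O)=C(C(C)=O)C2=O)c(O)c(C)c1OC | intermediate
25 | aspidin AB, 2-acetyl-4-[(3-butanoyl-2,6-dihydroxy-4-methoxy-5-methylphenyl)methyl]-3,5-dihydroxy-6,6-dimethylcyclohexa-2,4-dien-1-one | CCCC(=O)c1c(O)c(CC2=C(O)C(C)(C)C(=O)C(C(C)=O)=C2O)c(O)c(C)c1OC | target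

Total step count: 9. Longest linear sequence: 7 (steps 2, 3, 4, 5, 6, 7 and 9; the sequence through step 1 is equally long).

Steps most likely to fail

Step 3 (key step). The vinylogous-ester resonance of 5 may slow the first electrocyclic opening. At the temperature then required, the volatile ynol ether could be lost to oligomerisation, or the ketene could be captured by phenol already formed. The fallback sets out from 3 and comes back at 7, and thus at 10. It generates the same vinylketene 6 at or below room temperature by 1,4-dehydrochlorination instead of by ring opening. Commercial isopropyl acetoacetate is converted with HC(O-i-Pr)3 and catalytic H2SO4 in i-PrOH into propan-2-yl (E)-3-(propan-2-yloxy)but-2-enoate F1. KOH in aqueous EtOH followed by careful acidification gives (E)-3-(propan-2-yloxy)but-2-enoic acid F2, and oxalyl chloride gives (E)-3-(propan-2-yloxy)but-2-enoyl chloride F3. Slow addition of Et3N to F3 and 3 in toluene should form 6, which is trapped in situ as 7. Heating the filtered solution then completes the 4π/6π sequence to 10.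

Step 5. Deprotonation may be slow or misdirected (lateral at the C5 methyl, or at C3), and the hindered aryllithium may take a proton from the amide instead of adding to it. The fallback sets out from 10 and comes back at 20, by-passing steps 4 to 7. It uses the free C4 hydroxyl to occupy C3 first, so that C1 is the only ring carbon left. Magnesium-phenoxide ortho-formylation (MgCl2, Et3N, paraformaldehyde, MeCN, reflux; Casnati–Skattebøl formylation) gives 2-hydroxy-4-methoxy-3-methyl-6-(propan-2-yloxy)benzaldehyde F4. BCl3 then cleaves the isopropyl ether, which is now ortho to the aldehyde, while the methyl ether is para to it and unchelated; this gives 2,6-dihydroxy-4-methoxy-3-methylbenzaldehyde F5. Friedel–Crafts acylation with butanoyl chloride and AlCl3 (O-acylation and Fries migration from the C2 oxygen) places the butyryl group at C1 and gives 20.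

Step 9. Condensation of the electron-rich, doubly hydrogen-bonded aldehyde may be sluggish. A second molecule of 23 may add before hydride transfer, or an ortho hydroxyl may cyclise onto ring B. The fallback sets out from 18, uses 23 and comes back at 25, by-passing step 7. It brings in the bridge carbon at the amine oxidation level. Mannich reaction of 18 with Eschenmoser's salt at its only free ring carbon gives 1-{3-[(dimethylamino)methyl]-2,4-dihydroxy-6-methoxy-5-methylphenyl}butan-1-one F6. Heating F6 with 23 in dioxane should expel the amine to give the ortho-quinone methide 4-butanoyl-5-hydroxy-3-methoxy-2-methyl-6-methylidenecyclohexa-2,4-dien-1-one F7, which is captured by the nucleophilic ring carbon of 23.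

Further compounds
F1 | step 3 | propan-2-yl (E)-3-(propan-2-yloxy)but-2-enoate | CC(C)OC(=O)/C=C(C)/OC(C)C
F2 | step 3 | (E)-3-(propan-2-yloxy)but-2-enoic acid | OC(=O)/C=C(C)/OC(C)C
F3 | step 3 | (E)-3-(propan-2-yloxy)but-2-enoyl chloride | ClC(=O)/C=C(C)/OC(C)C
F4 | step 5 | 2-hydroxy-4-methoxy-3-methyl-6-(propan-2-yloxy)benzaldehyde | O=Cc1c(O)c(C)c(OC)cc1OC(C)C
F5 | step 5 | 2,6-dihydroxy-4-methoxy-3-methylbenzaldehyde | O=Cc1c(O)c(C)c(OC)cc1O
F6 | step 9 | 1-{3-[(dimethylamino)methyl]-2,4-dihydroxy-6-methoxy-5-methylphenyl}butan-1-one | CCCC(=O)c1c(O)c(CN(C)C)c(O)c(C)c1OC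
F7 | step 9 | 4-butanoyl-5-hydroxy-3-methoxy-2-methyl-6-methylidenecyclohexa-2,4-dien-1-one | CCCC(=O)C1=C(O)C(=C)C(=O)C(C)=C1OC
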